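In each earlier run the amount of product at the plateau matched the amount of coupling partner charged, whatever the substrate charge was.

| setting | winter | summer | autumn | oak | maple | cedar | larch |
|---|---|---|---|---|---|---|---|
| substrate | 0.42 M | 0.66 M | 0.30 M | 0.30 M | 0.30 M | 0.30 M | 0.30 M |
| coupling partner | 0.21 M | 0.21 M | 0.10 M | 0.210 M | 0.210 M | 0.210 M | 0.210 M |
| temperature | 40 °C | 73 °C | 40 °C | 25 °C | 85 °C | 55 °C |  |
| remark | run made earlier | run made earlier | run made earlier |  |  |  | at 25 °C until 15 min, from then on at 85 °C |
| time |  |  |  | 50 min | 50 min | 50 min | 50 min |

- winter (time / min: product / %): 1.33: 44.8; 2.00: 47.7; 3.00: 48.4; 4.00: 49.4; 6.00: 50.3; 10.0: 50.2; 15.0: 50.5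
- summer (time / min: product / %): 0.333: 32.1; 0.667: 31.7; 1.00: 31.6; 1.33: 33.3; 2.00: 31.8; 2.50: 32.1; 3.00: 31.6
- autumn (time / min: product / %): 1.33: 29.4; 2.50: 32.3; 4.00: 33.8; 8.00: 32.4; 15.0: 33.5

(each reading ± 0.5 percentage points)

- which flask leads in amount of product, in percent of the substrate charged ("all alike" within 1.5 percentage points) (oak / maple / cedar / larch / all alike)
- how much product is there at the end, in percent of the substrate charged: oak
- how much product is there at the end, in percent of the substrate charged: maple
- how much product is there at the end, in percent of the substrate charged: cedar
- how much product is there at the end, in percent of the substrate charged: larch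

- a reading or a percentage of product counts all its forms, free or not

I turned the last readings into molar amounts:

winter: 0.212 M of product from 0.21 M of coupling partner
summer: 0.209 M of product from 0.21 M of coupling partner
autumn: 0.101 M of product from 0.10 M of coupling partner

So I took the coupling partner as the limiting reagent, reacting one for one with substrate. For the new flasks that gives 70.0%, and I called this the ceiling: coupling partner charged over substrate charged.

Then I asked what the opposite outcome required. For the flasks to part, one had to end more than 1.5 percentage points below the ceiling. In oak, the coolest flask, that meant at least 0.00450 M of coupling partner still unreacted at the end. I assumed a rate first order in each charge, with A and B the charges and a and b what is left of them: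

k·t = ln(B·a/(A·b))/(A−B)

needed for that shortfall in oak: k = 0.00995 M⁻¹ s⁻¹
read from the first autumn reading: k = 0.112 M⁻¹ s⁻¹

The reading at 40 °C stands 11.3 times above the needed value, so on that rate law a shortfall in oak called for k to drop by that factor on cooling to 25 °C. The runs show no rate at a lower temperature, so this was my judgement, and I did not expect so steep a fall.

A second way to part was loss of product in the heat. From first to last the summer readings moved by 0.5 points against a scatter of 0.5 points, and their full span, set by the high reading at 1.33 min, was 1.7 points, though this was over 3.00 min at 73 °C and not at 85 °C. I committed to the ceiling in all four flasks.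

The forecast said “the partner limits it” and gave 69.8% for oak, 70% for maple, 70% for cedar, 70% for larch, and all alike.

The flasks gave 69.8% for oak, 70.0% for maple, 70.0% for cedar and 70.0% for larch: all alike.

    substrate + coupling partner → product + by-product (k = 0.0980 M⁻¹ s⁻¹, Ea = 66.0 kJ mol⁻¹)
    coupling partner ⇌ dormant form (K = 3.40, k = 0.0170 s⁻¹, Ea = 91.0 kJ mol⁻¹, ΔH = −31.0 kJ mol⁻¹)
    crystals ⇌ product, rate k3*(cs3 - [product]) while solid is left; crystals form when [product] > cs3 (solubility = 4.70 mM, k = 0.0350 s⁻¹)
    (constants at 25 °C)

Oak ended at 69.8% against its ceiling of 70.0%, with 0.053% of its coupling partner left free. I carried the ceiling to a neighbour of oak charged with 0.052 M of coupling partner, its substrate and time held as in oak. There the ratio is 0.173 equiv, so the ceiling is 17.3%, and that flask gave 17.3%. Its coupling partner stood at 0% at 50.0 min, and 83% of its substrate remained unbound.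

(The data come from a simulation from invented constants; noise was put on by code.)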